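The tetrasubstituted C3=C4 double bond of the furan-2(5H)-one ring carries the lactone carbonyl carbon C2 and the enol carbon C5 cis to each other, and the synthesis rests on this feature. One nickel-mediated operation adds CO2 (future C2) and an alkynyl group (future C5 with its exocyclic carbon) syn across an alkyne. That alkyne already carries the (R)-silyloxybutyl chain on C3 and a tributylstannyl bromine surrogate on C4, so the precursor is an (R)-1-stannyl-3-silyloxyhex-1-yne. Tin-to-bromine exchange and an anti iodolactonisation, which closes O1–C5 and sets the (E)-iodomethylidene, finish the target.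

Key step: step 5

Remark on the chemistry: the target is read as (5E)-4-bromo-3-[(1R)-1-hydroxybutyl]-5-(iodomethylidene)furan-2(5H)-one, with ring atoms numbered O1, C2 (carbonyl), C3, C4, C5 throughout; MeLi·LiBr and lithium (trimethylsilyl)acetylide are taken as purchased solutions.

Step 1
Reactants: 1 butanoyl chloride; 2 bis(trimethylsilyl)acetylene
Product: 3 1-(trimethylsilyl)hex-1-yn-3-one
Conditions: AlCl3, CH2Cl2, 0 °C
Reagents that add atoms: none
Why: Friedel–Crafts-type acylation in which the acylium–AlCl3 complex attacks the silylalkyne at the silicon-bearing carbon and loss of Me3SiCl gives the ynone, which is too electron-poor to react a second time.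

Step 2
Reactants: 3 1-(trimethylsilyl)hex-1-yn-3-one
Product: 4 (3R)-1-(trimethylsilyl)hex-1-yn-3-ol
Conditions: Ru[(R,R)-TsDPEN](p-cymene) (0.5 mol %), i-PrOH, rt
Reagents that add atoms: none
Why: Noyori asymmetric transfer hydrogenation, in which the (R,R)-TsDPEN ruthenium hydride transfers hydride and proton through the six-membered transition state with the alkynyl group in the place of the aryl group of an aryl ketone, which should set the (R)-carbinol and leave the C≡C–Si unit untouched.

Step 3
Reactants: 4 (3R)-1-(trimethylsilyl)hex-1-yn-3-ol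
Product: 5 tert-butyl(dimethyl){[(3R)-1-(trimethylsilyl)hex-1-yn-3-yl]oxy}silane
Conditions: TBSCl, imidazole, DMF, rt
Reagents that add atoms: tert-butyldimethylsilyl chloride (TBSCl), CC(C)(C)[Si](C)(C)Cl
Why: Silyl ether formation through the N-silylimidazolium intermediate protects the only acidic hydrogen before the organometallic steps.

Step 4
Reactants: 5 tert-butyl(dimethyl){[(3R)-1-(trimethylsilyl)hex-1-yn-3-yl]oxy}silane
Product: 7 tributyl[(3R)-3-{[tert-butyl(dimethyl)silyl]oxy}hex-1-yn-1-yl]stannane, via lithium acetylide 6 (not isolated)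
Conditions: MeLi·LiBr, THF, 0 °C to rt; then Bu3SnCl, −78 °C to rt
Reagents that add atoms: tributyltin chloride (Bu3SnCl), CCCC[Sn](Cl)(CCCC)CCCC
Why: Nucleophilic desilylation of the alkynylsilane by MeLi (loss of Me4Si) gives the lithium acetylide, which Bu3SnCl stannylates at carbon (silicon–tin exchange), while the TBS ether and the carbinol centre are not touched.

Step 5
Reactants: 7 tributyl[(3R)-3-{[tert-butyl(dimethyl)silyl]oxy}hex-1-yn-1-yl]stannane
Product: 9 (2E)-2-[(1R)-1-{[tert-butyl(dimethyl)silyl]oxy}butyl]-3-(tributylstannyl)-5-(trimethylsilyl)pent-2-en-4-ynoic acid, via oxanickelacyclopentenone 8 (not isolated)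
Conditions: Ni(cod)2 (1.1 equiv), DBU, CO2 (1 atm), THF, 0 °C; then Me3SiC≡CZnCl (from Me3SiC≡CLi and ZnCl2), 0 °C to rt; cold 1 M HCl
Reagents that add atoms: carbon dioxide, O=C=O; [(trimethylsilyl)ethynyl]zinc chloride, C[Si](C)(C)C#C[Zn]Cl
Why: DBU-ligated zerovalent nickel couples the alkyne with CO2 by oxidative cyclization to nickelalactone 8, in which the new C–CO2 bond (future C2–C3) lies at the carbinol-bearing alkyne carbon and nickel sits on the tin-bearing carbon. Transmetalation with the alkynylzinc at the Ni–O bond and C(sp2)–C(sp) reductive elimination then form the future C4–C5 bond, so the overall addition is syn and carboxyl and alkynyl end up cis. The closest known reaction type is the nickel-mediated alkylative or arylative carboxylation of alkynes, silylalkynes included, with CO2 and organozinc reagents through such nickelalactones; here the organozinc is an alkynylzinc and the directing group is tin. No ring of the target is closed in this step; the only ring formed is the transient five-membered nickelalactone, closed by oxidative cyclization of alkyne, CO2 and nickel. No new stereocentre arises, the remote (R)-carbinol is retained, and the alkene geometry follows from the cis geometry of the metallacycle. The step needs regioselectivity (CO2 at the carbon remote from tin), which the stannyl group should secure by stabilising the adjacent Ni–C bond as silyl groups do, and chemoselectivity over nickel insertion into the C(sp)–Sn bond, which the low temperature and the fast DBU-accelerated CO2 coupling favour.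

Step 6
Reactants: 9 (2E)-2-[(1R)-1-{[tert-butyl(dimethyl)silyl]oxy}butyl]-3-(tributylstannyl)-5-(trimethylsilyl)pent-2-en-4-ynoic acid
Product: 10 (2E)-3-bromo-2-[(1R)-1-{[tert-butyl(dimethyl)silyl]oxy}butyl]-5-(trimethylsilyl)pent-2-en-4-ynoic acid
Conditions: Br2 (1.0 equiv), CH2Cl2, −78 °C
Reagents that add atoms: bromine, BrBr
Why: Electrophilic ipso bromodestannylation of the alkenylstannane proceeds with retention of the alkene geometry and is much faster than addition of bromine to the silylalkyne or the electron-poor alkene, so tin on C4 should be replaced cleanly by bromine.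

Step 7
Reactants: 10 (2E)-3-bromo-2-[(1R)-1-{[tert-butyl(dimethyl)silyl]oxy}butyl]-5-(trimethylsilyl)pent-2-en-4-ynoic acid
Product: 11 (2E)-3-bromo-2-[(1R)-1-hydroxybutyl]pent-2-en-4-ynoic acid
Conditions: TBAF, THF, 0 °C to rt; aq. NH4Cl
Reagents that add atoms: none
Why: Fluoride-mediated desilylation cleaves both the C(sp)–SiMe3 bond and the secondary TBS ether (strong Si–F bond) while the carboxylate, the vinyl bromide and the carbinol centre are unaffected.

Step 8
Reactants: 11 (2E)-3-bromo-2-[(1R)-1-hydroxybutyl]pent-2-en-4-ynoic acid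
Product: 12 (5E)-4-bromo-3-[(1R)-1-hydroxybutyl]-5-(iodomethylidene)furan-2(5H)-one
Conditions: I2, NaHCO3, MeCN, 0 °C to rt, dark
Reagents that add atoms: iodine, II
Why: Iodolactonisation in which the carboxylate, held cis to the ethynyl group, attacks the internal carbon of the iodine-activated terminal alkyne in a 5-exo-dig closure with anti addition of O and I, which forms O1–C5 and places iodine trans to O1 (the 5E isomer), while the hydroxyl group on the other side of the alkene cannot reach the alkyne.

Compound list
1 | butanoyl chloride | CCCC(=O)Cl | starting material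
2 | bis(trimethylsilyl)acetylene | C[Si](C)(C)C#C[Si](C)(C)C | starting material
3 | 1-(trimethylsilyl)hex-1-yn-3-one | CCCC(=O)C#C[Si](C)(C)C | intermediate
4 | (3R)-1-(trimethylsilyl)hex-1-yn-3-ol | CCC[C@@H](O)C#C[Si](C)(C)C | intermediate
5 | tert-butyl(dimethyl){[(3R)-1-(trimethylsilyl)hex-1-yn-3-yl]oxy}silane | CCC[C@@H](O[Si](C)(C)C(C)(C)C)C#C[Si](C)(C)C | intermediate
6 | lithium (3R)-3-{[tert-butyl(dimethyl)silyl]oxy}hex-1-yn-1-ide (lithium acetylide) | CCC[C@@H](O[Si](C)(C)C(C)(C)C)C#C[Li] | intermediate
7 | tributyl[(3R)-3-{[tert-butyl(dimethyl)silyl]oxy}hex-1-yn-1-yl]stannane | CCC[C@@H](O[Si](C)(C)C(C)(C)C)C#C[Sn](CCCC)(CCCC)CCCC | intermediate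
8 | 4-[(1R)-1-{[tert-butyl(dimethyl)silyl]oxy}butyl]-3-(tributylstannyl)-1-oxa-2-nickelacyclopent-3-en-5-one (oxanickelacyclopentenone; DBU ligands on nickel omitted) | CCC[C@@H](O[Si](C)(C)C(C)(C)C)C1=C([Sn](CCCC)(CCCC)CCCC)[Ni]OC1=O | intermediate
9 | (2E)-2-[(1R)-1-{[tert-butyl(dimethyl)silyl]oxy}butyl]-3-(tributylstannyl)-5-(trimethylsilyl)pent-2-en-4-ynoic acid | CCC[C@@H](O[Si](C)(C)C(C)(C)C)/C(C(=O)O)=C(/C#C[Si](C)(C)C)[Sn](CCCC)(CCCC)CCCC | intermediate
10 | (2E)-3-bromo-2-[(1R)-1-{[tert-butyl(dimethyl)silyl]oxy}butyl]-5-(trimethylsilyl)pent-2-en-4-ynoic acid | CCC[C@@H](O[Si](C)(C)C(C)(C)C)/C(C(=O)O)=C(/C#C[Si](C)(C)C)Br | intermediate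
11 | (2E)-3-bromo-2-[(1R)-1-hydroxybutyl]pent-2-en-4-ynoic acid | CCC[C@@H](O)/C(C(=O)O)=C(/C#C)Br | intermediate
12 | (5E)-4-bromo-3-[(1R)-1-hydroxybutyl]-5-(iodomethylidene)furan-2(5H)-one | CCC[C@@H](O)C1=C(Br)/C(=C\I)OC1=O | target

Total step count: 8. Longest linear sequence: 8 steps (1 and 2 to 12).

Steps most likely to fail

Step 5. The oxidative cyclization may lose regiocontrol because both alkyne substituents are bulky, nickel may insert into the C(sp)–Sn bond instead of binding the alkyne, and the alkenyl–tin bond may be protonated during the acidic work-up. The fallback sets out from 7 and makes the same two bonds on zirconium without nickel or acid. In one flask, 7 would be treated with Cp2ZrEt2 (from Cp2ZrCl2 and EtMgBr), then with 2-(trimethylsilyl)ethyl chloroformate, then with CuCl and (bromoethynyl)trimethylsilane. This zirconocene-mediated ester formation followed by copper-mediated alkynylation should give 2-(trimethylsilyl)ethyl (2E)-2-[(1R)-1-{[tert-butyl(dimethyl)silyl]oxy}butyl]-3-(tributylstannyl)-5-(trimethylsilyl)pent-2-en-4-ynoate F1. Br2 at −78 °C should convert it into 2-(trimethylsilyl)ethyl (2E)-3-bromo-2-[(1R)-1-{[tert-butyl(dimethyl)silyl]oxy}butyl]-5-(trimethylsilyl)pent-2-en-4-ynoate F2. TBAF then removes the silylethyl ester, the alkynyl silyl group and the TBS ether together, and the fallback comes back to the route at 11.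

Step 8. Ring closure may take the 6-endo-dig course to the iodopyranone, and the hindered vinyl iodide may isomerise under iodine and light. The fallback sets out from 11 and separates ring closure from iodination. Cyclization with Hg(OCOCF3)2 in CH2Cl2 (anti oxymercuration, strongly favouring attack at the internal alkyne carbon) followed by exchange with aqueous NaCl should give (5E)-4-bromo-5-[(chloromercurio)methylidene]-3-[(1R)-1-hydroxybutyl]furan-2(5H)-one F3. Iododemercuration with I2 proceeds with retention and comes back to the route at 12.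

Step 7. Under basic fluoride the carboxylate may add to the freed alkyne before iodine is present (premature lactonisation), or the enynoic acid may decompose. The fallback sets out from 10 and moves the removal of the TBS group to the end under acidic conditions. K2CO3 in MeOH at 0 °C removes only the alkynyl silyl group to give (2E)-3-bromo-2-[(1R)-1-{[tert-butyl(dimethyl)silyl]oxy}butyl]pent-2-en-4-ynoic acid F4. Iodolactonisation (I2, NaHCO3, MeCN) gives (5E)-4-bromo-3-[(1R)-1-{[tert-butyl(dimethyl)silyl]oxy}butyl]-5-(iodomethylidene)furan-2(5H)-one F5. HF·pyridine in THF cleaves the TBS ether and comes back to the route at 12.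

Further compounds
F1 | step 5 | 2-(trimethylsilyl)ethyl (2E)-2-[(1R)-1-{[tert-butyl(dimethyl)silyl]oxy}butyl]-3-(tributylstannyl)-5-(trimethylsilyl)pent-2-en-4-ynoate | CCC[C@@H](O[Si](C)(C)C(C)(C)C)/C(C(=O)OCC[Si](C)(C)C)=C(/C#C[Si](C)(C)C)[Sn](CCCC)(CCCC)CCCC
F2 | step 5 | 2-(trimethylsilyl)ethyl (2E)-3-bromo-2-[(1R)-1-{[tert-butyl(dimethyl)silyl]oxy}butyl]-5-(trimethylsilyl)pent-2-en-4-ynoate | CCC[C@@H](O[Si](C)(C)C(C)(C)C)/C(C(=O)OCC[Si](C)(C)C)=C(/C#C[Si](C)(C)C)Br
F3 | step 8 | (5E)-4-bromo-5-[(chloromercurio)methylidene]-3-[(1R)-1-hydroxybutyl]furan-2(5H)-one | CCC[C@@H](O)C1=C(Br)/C(=C\[Hg]Cl)OC1=O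
F4 | step 7 | (2E)-3-bromo-2-[(1R)-1-{[tert-butyl(dimethyl)silyl]oxy}butyl]pent-2-en-4-ynoic acid | CCC[C@@H](O[Si](C)(C)C(C)(C)C)/C(C(=O)O)=C(/C#C)Br
F5 | step 7 | (5E)-4-bromo-3-[(1R)-1-{[tert-butyl(dimethyl)silyl]oxy}butyl]-5-(iodomethylidene)furan-2(5H)-one | CCC[C@@H](O[Si](C)(C)C(C)(C)C)C1=C(Br)/C(=C\I)OC1=O
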